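In a one-step world with the gas held, the starting material falls exponentially towards some level, and that level is what must be found for the flask.

all flasks: starting material 0.020 M
- ochre: second substrate 1.5 equiv; gas 9 mM (held); run made earlier
- flask: second substrate 1.00 equiv; gas 9.0 mM (held); time 8.0 h

- ochre (time / min: starting material / %, target / %): 4.00: 74.4, 24.9; 6.00: 65.1, 34.7; 8.00: 57.4, 43.9; 15.0: 34.0, 67.3; 20.0: 24.3, 75.0; 30.0: 13.2, 87.9; 50.0: 4.0, 95.8

(readings scatter by 1 percentage point)

- the state of affairs at 8.0 h: stopped, and by what, or still going (it is still moving / all of the starting material has reacted / forward and back rates have come level)
- part of the starting material gone at 8.0 h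
- the target standing at 8.0 h, as a percentage of the starting material charged

- the numbers in the tables scatter by 1 percentage point (one standard deviation)
- at the start none of the gas is in solution
- the reaction counts as stopped when no species that holds the starting material changes by six tenths of a point or more over the second half of the time

One end is a step that runs one way. The ochre run falls from 57.4 % at 8.00 min to 13.2 % at 30.0 min, a half-life of 10.4 min. The flask's 8.0 h then holds 46.2 half-lives and leaves hardly any starting material. This line gives 3.47 % at 50.0 min, where the reading is 4.0 % with a scatter of 1 percentage point, so the ochre run does not exclude this end.

The other end is a step already in balance at that last reading. The standing ratio, target over starting material at the last ochre reading, a conditional equilibrium constant for this gas level, reads 23.9. It leaves a share of one part in one plus the ratio, 4.01 %.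

The ratio was still 6.66 at 30.0 min. The flask holds the same gas level but 1.00 equiv of second substrate against 1.5 equiv in the ochre run. Taking the ratio over unchanged, this text's own reckoning places the flask between the two ends, with about 96.0 % gone at the second end and the scatter of that reading on this figure.

The forecast says all of the starting material has reacted, with conversion 99.5 % (91 % to 100 %) and target 99 % (89 % to 100 %), adding “The residual risk is a hidden reversibility, which could leave up to about 10%”. Its conversion stands nearer the first end, above the 96.0 % of the second end.

The flask gives: forward and back rates have come level, conversion 97.2 %, target 97.1 %.

    starting material + coupling partner ⇌ target (K = 3900 L mol⁻¹, k = 0.140 L mol⁻¹ s⁻¹)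
    second substrate + coupling partner ⇌ second product (K = 140 L mol⁻¹, k = 0.0520 L mol⁻¹ s⁻¹)
    gas ⇌ coupling partner, rate k3*(csat - [coupling partner]) (kL = 0.100 s⁻¹)
    starting material → decomposition product (k = 6.00 × 10⁻⁷ s⁻¹)
    second substrate ⇌ dormant form (K = 0.490, k = 5.90 × 10⁻⁴ s⁻¹)

At 8.00 h the flask stands at a ratio of 35.1, and its 2.77 % of starting material is less than the 4.01 % of the second end. At 80.0 h the flask holds 2.75 %. The neighbouring flask with 0.250 equiv of second substrate gives the same ratio, 35.1, with 2.77 % of starting material left, while its second product stands at 0.00229 M against 0.00916 M in the flask.

(The data were computed with made-up constants, and the scatter is random.)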